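**Retrosynthetic overview**
1. C–O disconnection first: the C12 carboxyl of the sesquiterpene half is traced back to the vinylic CH3 of (−)-β-caryophyllene (1). The key step is a site- and geometry-retentive C–H → C–O oxygenation (via 2–4) to allylic alcohol 5, then enal 6 → acid 7.
2. The cyclohexene is cut by a retro-[4+2] (labdane C15–caryophyllane C5 and labdane C12–caryophyllane C4) into dienophile 7 and trans-communic acid (8), which already carries all four labdane stereocentres.
3. Ring order: the cyclobutane and nine-membered ring (in 1) and the decalin (in 8) are bought. The cyclohexene of 9 is the only ring made, last, and its formation sets the three new stereocentres.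

Assumption: trans-communic acid (the main diterpene acid of Juniperus/Cupressus resins, sold by natural-product suppliers) is taken as the purchasable labdane half; it is not a cheap bulk chemical.
Numbering used: caryophyllane C12 = CH3 on C4, C13 = exocyclic CH2 on C8; labdane numbering for 8. "Ring-trans" means C3 and C6 trans across C4=C5 as in 1; the CIP label becomes 4Z once C12 carries oxygen.

**Step 1**
Reactants: 1 (−)-β-caryophyllene
Product: 5 12-hydroxy-β-caryophyllene (ring-trans allylic alcohol), via allylpotassium 2 (not isolated), via peroxyborate ate complex 3 (not isolated), via allyl pinacol borate 4 (not isolated)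
Conditions: n-BuLi, KOtBu (1.05 equiv each), THF, −78 → −50 °C, 1 h; then tBuOO–Bpin (1.3 equiv, pre-formed from MeO–Bpin + anhydrous tBuOOH, MeOH stripped), −78 → 0 °C; H2O
Reagents that add atoms: tert-butylperoxy-pinacolborane, CC(C)(C)OOB1OC(C)(C)C(C)(C)O1 (O of 5; boron ester of 3 and 4; made from tert-butyl hydroperoxide, CC(C)(C)OO, and MeO–Bpin, COB1OC(C)(C)C(C)(C)O1); potassium tert-butoxide, CC(C)(C)[O-].[K+] (K+ of 2 and 3)
Why: Proposed new method: the superbase should remove a proton only from the vinylic CH3 (primary allylic C–H, always aligned with the π-system, whereas the ring CH2 groups flanking the twisted trans-olefin lie near its nodal plane) to give the endo allylpotassium 2, which is configurationally stable below −50 °C; 2 attacks boron of the boron-bound peroxide through its unsubstituted terminus to give ate complex 3, whose allyl group then migrates from B to O with loss of tBuO− (the same stereoretentive 1,2-shift as in alkaline peroxide oxidation of boronates, with no allylic transposition and no rotation about C4=C5), so the C12–O bond forms with the trans-cyclononene geometry intact; the closest known reaction types are the Schlosser superbase metalation/borylation/peroxide oxidation of terpenes and the oxenoid (LiOOtBu) hydroxylation of organolithiums, and what is new is the single boron-templated electrophilic-oxygen reagent and its use on a strained E-cycloalkene.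

**Step 2**
Reactants: 5 12-hydroxy-β-caryophyllene
Product: 7 β-caryophyllen-12-oic acid (ring-trans enoic acid), via β-caryophyllen-12-al 6 (not isolated)
Conditions: TEMPO (10 mol %), PhI(OAc)2, CH2Cl2, 0 °C → rt; then t-BuOH/H2O, 2-methyl-2-butene (30 equiv), NaH2PO4, NaClO2, 0 °C
Reagents that add atoms: sodium chlorite, [Na+].[O-]Cl=O
Why: Oxoammonium (TEMPO/PhI(OAc)2) oxidation of the primary allylic alcohol to the enal, followed in the same flask by Pinnick oxidation with HOCl scavenged by 2-methyl-2-butene, touches neither C=C bond and offers no strong nucleophile for addition–elimination, so the ring-trans geometry is kept; no stereocentre is formed.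

**Step 3**
Reactants: 7 β-caryophyllen-12-oic acid; 8 trans-communic acid
Product: 9 target C35 diacid
Conditions: 7 (1.5 equiv), BHT (cat.), PhMe (2 M), 100 °C, sealed tube, 48 h; RP-HPLC
Reagents that add atoms: none
Why: Intermolecular Diels–Alder reaction of the strain-activated trans-cyclononene enoic acid with the 12E-diene: the unsubstituted diene terminus C15 bonds to the β-carbon C5 ("ortho" rule of the 1-alkyl diene), suprafacial addition keeps C3/C6 trans, the endo-CO2H transition state places C11H2 cis to CO2H (labdane C12 R), and attack on the exposed outer face of the olefin in its major conformer (the face epoxidised in natural caryophyllene oxide) sets caryophyllane C4 S and C5 S.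

**Compound list**
1 | (−)-β-caryophyllene, (1R,4E,9S)-4,11,11-trimethyl-8-methylenebicyclo[7.2.0]undec-4-ene | C=C1CC/C=C(\C)/CC[C@@H]2[C@@H]1CC2(C)C | starting material
2 | C12-allylpotassium of 1 (endo, ring-trans geometry kept; in-flask species) | C=C1CC/C=C(\[CH2-])/CC[C@@H]2[C@@H]1CC2(C)C.[K+] | intermediate
3 | potassium (β-caryophyllen-12-yl)(tert-butylperoxy)(pinacolato)borate (in-flask species) | C=C1CC/C=C(\C[B-]3(OOC(C)(C)C)OC(C)(C)C(C)(C)O3)/CC[C@@H]2[C@@H]1CC2(C)C.[K+] | intermediate
4 | 12-(pinacolboryloxy)-β-caryophyllene (in-flask species) | C=C1CC/C=C(\COB3OC(C)(C)C(C)(C)O3)/CC[C@@H]2[C@@H]1CC2(C)C | intermediate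
5 | 12-hydroxy-β-caryophyllene, [(1R,4Z,9S)-11,11-dimethyl-8-methylenebicyclo[7.2.0]undec-4-en-4-yl]methanol (ring-trans) | C=C1CC/C=C(\CO)/CC[C@@H]2[C@@H]1CC2(C)C | intermediate
6 | β-caryophyllen-12-al, (1R,4Z,9S)-11,11-dimethyl-8-methylenebicyclo[7.2.0]undec-4-ene-4-carbaldehyde (ring-trans; in-flask species) | C=C1CC/C=C(\C=O)/CC[C@@H]2[C@@H]1CC2(C)C | intermediate
7 | β-caryophyllen-12-oic acid, (1R,4Z,9S)-11,11-dimethyl-8-methylenebicyclo[7.2.0]undec-4-ene-4-carboxylic acid (ring-trans) | C=C1CC/C=C(\C(=O)O)/CC[C@@H]2[C@@H]1CC2(C)C | intermediate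
8 | trans-communic acid, (1S,4aR,5S,8aR)-1,4a-dimethyl-6-methylene-5-[(2E)-3-methylpenta-2,4-dien-1-yl]decahydronaphthalene-1-carboxylic acid | C=C/C(C)=C/C[C@H]1C(=C)CC[C@@H]2[C@]1(C)CCC[C@]2(C)C(=O)O | starting material
9 | target: [4+2] adduct with the cyclohexene fused at caryophyllane C4/C5, 4-CO2H, Δ13(14) with 13-CH3, labdan-19-oic acid side; caryophyllane 1R,4S,5S,9S, labdane 4S,5R,9S,10R,12R | C=C1CC[C@H]2CC=C(C)[C@@H](C[C@H]3C(=C)CC[C@@H]4[C@]3(C)CCC[C@]4(C)C(=O)O)[C@]2(C(=O)O)CC[C@@H]2[C@@H]1CC2(C)C | target

**Totals**
Total steps: 3. Longest linear sequence: 3 (1 → 5 → 7 → 9); 8 enters in step 3.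

**Steps most likely to fail (all three steps of the route)**

Step 1 (proposed new method). The boron-bound peroxide may undergo electron transfer or be attacked at oxygen instead of boron, and some metalation at C7 is possible. The fallback uses known chemistry and sets out from 1. Allylpotassium 2, made in the same way, is trapped at −78 °C with iPrO–Bpin to give the potassium isopropoxy(allyl)borate F1. On NH4Cl work-up this gives the isolable allylboronate 12-(pinacolboryl)-β-caryophyllene F2. NaBO3·4H2O in THF/H2O then oxidises F2 through borate 4 to alcohol 5, where the route is rejoined. This is the established superbase metalation/borylation/oxidation sequence for allylic hydroxylation of terpenes; it shares the metalation with the main step, so it does not cover a failure of site selectivity in the deprotonation.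

Step 3. The thermal cycloaddition of two free acids may be slow or give regio-, endo/exo- or face-isomers. The fallback sets out from 7 and 8 and changes to Lewis-acid activation of masked acids. Allyl bromide/K2CO3 in DMF gives allyl β-caryophyllen-12-oate F4 and allyl trans-communate F5. Et2AlCl in CH2Cl2 at −40 °C promotes the ester-activated Diels–Alder reaction, with stronger ortho and endo preference, to the diallyl ester of the adduct F6. Pd(PPh3)4/morpholine then removes both hindered allyl esters without touching the olefins and returns to the route at 9.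

Step 2. The strained enal or enoic acid may isomerise to the ring-cis form, or HOCl may attack an olefin. The fallback sets out from 5 and moves the carboxyl oxidation behind the cycloaddition. MnO2 in CH2Cl2 gives aldehyde 6, which is isolated. Its thermal Diels–Alder reaction with 8 (PhMe, 80 °C) gives the adduct aldehyde-acid F3, in which the former dienophile olefin is gone. Pinnick oxidation of F3 (NaClO2, NaH2PO4, 2-methyl-2-butene) comes back to the route at 9.

**Further compounds**
F1 | step 1 | potassium (β-caryophyllen-12-yl)(isopropoxy)(pinacolato)borate | C=C1CC/C=C(\C[B-]3(OC(C)C)OC(C)(C)C(C)(C)O3)/CC[C@@H]2[C@@H]1CC2(C)C.[K+]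
F2 | step 1 | 12-(pinacolboryl)-β-caryophyllene (ring-trans allylboronate) | C=C1CC/C=C(\CB3OC(C)(C)C(C)(C)O3)/CC[C@@H]2[C@@H]1CC2(C)C
F3 | step 2 | adduct aldehyde-acid (9 with CHO in place of the caryophyllane CO2H) | C=C1CC[C@H]2CC=C(C)[C@@H](C[C@H]3C(=C)CC[C@@H]4[C@]3(C)CCC[C@]4(C)C(=O)O)[C@]2(C=O)CC[C@@H]2[C@@H]1CC2(C)C
F4 | step 3 | allyl β-caryophyllen-12-oate (ring-trans) | C=C1CC/C=C(\C(=O)OCC=C)/CC[C@@H]2[C@@H]1CC2(C)C
F5 | step 3 | allyl trans-communate | C=C/C(C)=C/C[C@H]1C(=C)CC[C@@H]2[C@]1(C)CCC[C@]2(C)C(=O)OCC=C
F6 | step 3 | diallyl ester of 9 | C=C1CC[C@H]2CC=C(C)[C@@H](C[C@H]3C(=C)CC[C@@H]4[C@]3(C)CCC[C@]4(C)C(=O)OCC=C)[C@]2(C(=O)OCC=C)CC[C@@H]2[C@@H]1CC2(C)C
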